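**Plan**

- Numbering: C1 (aryloxy CH2), C2 and C3 (carbinols), C4, C5 (lactone CH), C6, C7 (α-carbon), C8 (lactone C=O). The retrosynthesis cuts, in this order, the exocyclic C7=CH2 bond, the ether bond C1–O(coumarin), the lactone bond C5–O, and the C2=C3 bond of an (E)-enoate.
- Forward: the C1–C8 chain is joined by olefination of tert-butyl 6-oxoheptanoate. The only ring made in the route, the γ-lactone O–C5–C6–C7–C8, is closed by oxidising a C5–H bond of the open-chain C8 acid. The preformed coumarin bicycle is attached at O1 afterwards, and the methylene comes last.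
- Enabling feature: C5 is the γ-carbon of the C8 carboxyl and, in the open chain, an unactivated CH2 between C4 and C6. One carboxylate-directed C–H oxidation can therefore create both the lactone ring and the C5 stereocentre.
- Stereochemistry: C3 comes from a Katsuki–Sharpless epoxidation (L-tartrate). C2 is set by inversion when CO2 opens that epoxide to the O1/O2 cyclic carbonate. C5 comes from the chiral manganese catalyst.
- The coumarin ether is made only after the oxidation, because an alkoxycoumarin (electron-rich arene, cinnamate-type alkene) would compete for the manganese oxidant. At that stage O1/O2 are a cyclic carbonate and the C3 hydroxyl, which has no α-hydrogen, is free.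

Key step: step 7

Remark: TIPSpdp = (S,S)-1,1'-bis{[5-(triisopropylsilyl)pyridin-2-yl]methyl}-2,2'-bipyrrolidine; the (S,S) complex is assumed to be the antipode matched to the C3 centre, which a trial with both antipodes has to confirm.

**Route**

Step 1
Reactants: 1 6-oxoheptanoic acid
Product: 2 tert-butyl 6-oxoheptanoate
Conditions: tBuOC(=NH)CCl3, BF3·OEt2 (cat.), cyclohexane/CH2Cl2, rt
Reagents that add atoms: tert-butyl 2,2,2-trichloroacetimidate, CC(C)(C)OC(=N)C(Cl)(Cl)Cl
Why: Acid-catalysed imidate esterification tert-butylates the carboxylic acid without touching the ketone and gives an ester that should survive hydride, base and titanium alkoxide and is later removed by acid alone.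

Step 2
Reactants: 2 tert-butyl 6-oxoheptanoate; 3 triethyl phosphonoacetate
Product: 4 8-tert-butyl 1-ethyl (2E)-3-methyloct-2-enedioate
Conditions: NaH, THF, 0 °C → 50 °C
Reagents that add atoms: triethyl phosphonoacetate (3), CCOC(=O)CP(=O)(OCC)OCC
Why: Horner–Wadsworth–Emmons olefination of the methyl ketone with the stabilised phosphonate anion should favour the (E)-enoate, and the minor (Z)-isomer is to be removed by chromatography here or at 5.

Step 3
Reactants: 4 8-tert-butyl 1-ethyl (2E)-3-methyloct-2-enedioate
Product: 5 tert-butyl (6E)-8-hydroxy-6-methyloct-6-enoate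
Conditions: iBu2AlH (2.2 equiv), CH2Cl2, −78 °C; aq. potassium sodium tartrate
Reagents that add atoms: none
Why: 1,2-Reduction of the conjugated ethyl ester by iBu2AlH at low temperature, which the hindered tert-butyl ester should resist, gives the (E)-allylic alcohol without touching the trisubstituted alkene.

Step 4
Reactants: 5 tert-butyl (6E)-8-hydroxy-6-methyloct-6-enoate
Product: 6 tert-butyl 5-[(2S,3S)-3-(hydroxymethyl)-2-methyloxiran-2-yl]pentanoate
Conditions: Ti(OiPr)4 (cat.), diethyl L-(+)-tartrate (cat.), tBuOOH, 4 Å molecular sieves, CH2Cl2, −20 °C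
Reagents that add atoms: tert-butyl hydroperoxide, CC(C)(C)OO
Why: Katsuki–Sharpless asymmetric epoxidation with L-(+)-tartrate should epoxidise this geraniol-type (E)-allylic alcohol on the face that gives the (2S,3S)-epoxy alcohol, which fixes C3 as 3S and sets C2 up for the inversion of step 5.

Step 5
Reactants: 6 tert-butyl 5-[(2S,3S)-3-(hydroxymethyl)-2-methyloxiran-2-yl]pentanoate
Product: 7 tert-butyl (6S)-6-hydroxy-6-[(4R)-2-oxo-1,3-dioxolan-4-yl]heptanoate
Conditions: Cs2CO3, CO2 (1 atm), 3 Å molecular sieves, DMF, 40 °C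
Reagents that add atoms: carbon dioxide, O=C=O
Why: Carboxylative opening of a 2,3-epoxy alcohol: the primary alkoxide adds to CO2 and the carbonate oxygen opens the epoxide at C2 in a 5-exo fashion with inversion (2S to 2R), while the C3–O bond and thus 3S stay untouched, so O1 and O2 emerge as a cyclic carbonate and the C3 hydroxyl is free.

Step 6
Reactants: 7 tert-butyl (6S)-6-hydroxy-6-[(4R)-2-oxo-1,3-dioxolan-4-yl]heptanoate
Product: 8 (6S)-6-hydroxy-6-[(4R)-2-oxo-1,3-dioxolan-4-yl]heptanoic acid
Conditions: CF3CO2H, CH2Cl2, 0 °C → rt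
Reagents that add atoms: none
Why: Acidolysis of the tert-butyl ester (E1 loss of 2-methylpropene) frees the carboxylic acid, the cyclic carbonate being acid-stable and the tertiary carbinol, next to the electron-poor carbonate carbon, being expected to resist ionisation at this temperature.

Step 7
Reactants: 8 (6S)-6-hydroxy-6-[(4R)-2-oxo-1,3-dioxolan-4-yl]heptanoic acid
Product: 9 (5S)-5-{(2S)-2-hydroxy-2-[(4R)-2-oxo-1,3-dioxolan-4-yl]propyl}oxolan-2-one
Conditions: (S,S)-Mn(TIPSpdp)(OTf)2 (2 mol%), aq. H2O2 (syringe pump), (CF3)2CHOH, 0 °C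
Reagents that add atoms: none
Why: Proposed new method: acid 8 binds divalent manganese as its carboxylate, H2O2 is cleaved at the metal to a pentavalent manganese oxo carboxylate, the oxo abstracts one hydrogen of the γ-methylene C5 by 1,7-hydrogen atom transfer, and the C5 radical is captured by the bound carboxylate oxygen before it can invert. The closest known reaction type is the manganese-catalysed, carboxylic-acid-directed γ-C–H lactonisation of alkanoic acids with H2O2 in fluorinated alcohols, which is enantioselective at unactivated methylene groups of branched and cyclic acids but has not been shown on an unbranched chain carrying a carbonate and a tertiary alcohol. The five-membered lactone (O–C5–C6–C7–C8) closes by C5–O bond formation between the ligated carboxylate oxygen and the C5 radical inside the coordination sphere of the metal. The C5 configuration is set by the chiral ligand, which must select the pro-S hydrogen of C5; retention in the oxygen transfer then gives 5S, and the catalyst antipode has to be matched against the remote C3 centre. Site selectivity for C5 over C4 and C6 rests on the carboxylate tether (γ before β and δ) and on inductive deactivation of C4, C2 and C1 by the C3 carbinol and the carbonate; C3 carries no hydrogen, and no arene or alkene is present at this stage.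

Step 8
Reactants: 9 (5S)-5-{(2S)-2-hydroxy-2-[(4R)-2-oxo-1,3-dioxolan-4-yl]propyl}oxolan-2-one
Product: 11 (5S)-5-[(2S,3R)-2,3,4-trihydroxy-2-methylbutyl]oxolan-2-one, via methyl tetrahydroxy ester 10 (not isolated)
Conditions: K2CO3 (cat.), MeOH, 0 °C → rt; then Amberlyst 15 (H+ form), rt
Reagents that add atoms: none
Why: Base-catalysed transesterification of the cyclic carbonate with methanol frees the triol, and acid then re-closes the γ-hydroxy methyl ester to the five-membered lactone, the only unstrained lactone available since the C3 and C2 hydroxyls would give seven- and eight-membered rings.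

Step 9
Reactants: 11 (5S)-5-[(2S,3R)-2,3,4-trihydroxy-2-methylbutyl]oxolan-2-one
Product: 12 (2R,3S)-2,3-dihydroxy-3-methyl-4-[(2S)-5-oxooxolan-2-yl]butyl 4-methylbenzenesulfonate
Conditions: TsCl (1.05 equiv), Bu2SnO (cat.), Et3N, CH2Cl2/MeCN, 0 °C → rt
Reagents that add atoms: 4-methylbenzenesulfonyl chloride, Cc1ccc(cc1)S(=O)(=O)Cl
Why: Tin-mediated regioselective sulfonylation through the 1,2-stannylene acetal should tosylate only the primary C1 hydroxyl, the secondary and tertiary hydroxyls being far less reactive.

Step 10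
Reactants: 12 (2R,3S)-2,3-dihydroxy-3-methyl-4-[(2S)-5-oxooxolan-2-yl]butyl 4-methylbenzenesulfonate
Product: 13 {(4R,5S)-2,2,5-trimethyl-5-[[(2S)-5-oxooxolan-2-yl]methyl]-1,3-dioxolan-4-yl}methyl 4-methylbenzenesulfonate
Conditions: Me2C(OMe)2, pyridinium 4-toluenesulfonate (cat.), acetone, rt
Reagents that add atoms: 2,2-dimethoxypropane, COC(C)(C)OC
Why: Acid-catalysed transketalisation ties the C2/C3 diol into an acetonide, which masks both hydroxyls for the basic steps that follow and leaves the sulfonate and the lactone untouched.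

Step 11
Reactants: 13 {(4R,5S)-2,2,5-trimethyl-5-[[(2S)-5-oxooxolan-2-yl]methyl]-1,3-dioxolan-4-yl}methyl 4-methylbenzenesulfonate; 14 umbelliferone
Product: 15 7-({(4R,5S)-2,2,5-trimethyl-5-[[(2S)-5-oxooxolan-2-yl]methyl]-1,3-dioxolan-4-yl}methoxy)-2H-chromen-2-one
Conditions: Cs2CO3, DMF, 80 °C
Reagents that add atoms: umbelliferone (14), Oc1ccc2ccc(=O)oc2c1
Why: Williamson ether synthesis in which the caesium phenoxide of umbelliferone displaces the primary tosylate at C1 by SN2, as in the alkylation of phenols with dioxolanylmethyl tosylates, forms the aryl ether without touching a stereocentre.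

Step 12
Reactants: 15 7-({(4R,5S)-2,2,5-trimethyl-5-[[(2S)-5-oxooxolan-2-yl]methyl]-1,3-dioxolan-4-yl}methoxy)-2H-chromen-2-one
Product: 18 7-({(4R,5S)-2,2,5-trimethyl-5-[[(2S)-4-methylidene-5-oxooxolan-2-yl]methyl]-1,3-dioxolan-4-yl}methoxy)-2H-chromen-2-one, via Mannich base 16 (not isolated), via trimethylammonium iodide 17 (not isolated)
Conditions: LiN(SiMe3)2, THF, −78 °C; CH2=NMe2+ I−, −78 °C → rt; then MeI, MeOH, rt; then aq. NaHCO3, CH2Cl2, rt
Reagents that add atoms: dimethylmethyleneiminium iodide (Eschenmoser's salt), C=[N+](C)C.[I-]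
Why: Mannich α-methylenation of a γ-lactone, in which the lithium enolate is aminomethylated by the iminium salt and quaternisation followed by base-induced β-elimination of trimethylamine (Hofmann type) gives the exocyclic C7=CH2, complete enolate formation at −78 °C being meant to keep the enolate from adding to the coumarin.

Step 13
Reactants: 18 7-({(4R,5S)-2,2,5-trimethyl-5-[[(2S)-4-methylidene-5-oxooxolan-2-yl]methyl]-1,3-dioxolan-4-yl}methoxy)-2H-chromen-2-one
Product: 19 (5S)-5-[(2S,3R)-2,3-dihydroxy-2-methyl-4-[(2-oxo-2H-chromen-7-yl)oxy]butyl]-3-methylideneoxolan-2-one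
Conditions: aq. HCl (2 M), THF, rt → 40 °C
Reagents that add atoms: none
Why: Acid-catalysed acetonide hydrolysis frees the C2/C3 diol under conditions to which the α-methylene lactone and the coumarin are stable, no base that could add to the methylene lactone being used.

**Compound list**

1 | 6-oxoheptanoic acid | CC(=O)CCCCC(=O)O | starting material
2 | tert-butyl 6-oxoheptanoate | CC(=O)CCCCC(=O)OC(C)(C)C | intermediate
3 | triethyl phosphonoacetate | CCOC(=O)CP(=O)(OCC)OCC | starting material
4 | 8-tert-butyl 1-ethyl (2E)-3-methyloct-2-enedioate | CCOC(=O)/C=C(\C)CCCCC(=O)OC(C)(C)C | intermediate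
5 | tert-butyl (6E)-8-hydroxy-6-methyloct-6-enoate | OC/C=C(\C)CCCCC(=O)OC(C)(C)C | intermediate
6 | tert-butyl 5-[(2S,3S)-3-(hydroxymethyl)-2-methyloxiran-2-yl]pentanoate | OC[C@@H]1O[C@@]1(C)CCCCC(=O)OC(C)(C)C | intermediate
7 | tert-butyl (6S)-6-hydroxy-6-[(4R)-2-oxo-1,3-dioxolan-4-yl]heptanoate | CC(C)(C)OC(=O)CCCC[C@](C)(O)[C@@H]1OC(=O)OC1 | intermediate
8 | (6S)-6-hydroxy-6-[(4R)-2-oxo-1,3-dioxolan-4-yl]heptanoic acid | OC(=O)CCCC[C@](C)(O)[C@@H]1OC(=O)OC1 | intermediate
9 | (5S)-5-{(2S)-2-hydroxy-2-[(4R)-2-oxo-1,3-dioxolan-4-yl]propyl}oxolan-2-one | O=C1CC[C@@H](C[C@](C)(O)[C@@H]2OC(=O)OC2)O1 | intermediate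
10 | methyl (4S,6S,7R)-4,6,7,8-tetrahydroxy-6-methyloctanoate | COC(=O)CC[C@H](O)C[C@](C)(O)[C@H](O)CO | intermediate (not isolated)
11 | (5S)-5-[(2S,3R)-2,3,4-trihydroxy-2-methylbutyl]oxolan-2-one | O=C1CC[C@@H](C[C@](C)(O)[C@H](O)CO)O1 | intermediate
12 | (2R,3S)-2,3-dihydroxy-3-methyl-4-[(2S)-5-oxooxolan-2-yl]butyl 4-methylbenzenesulfonate | O=C1CC[C@@H](C[C@](C)(O)[C@H](O)COS(=O)(=O)c2ccc(C)cc2)O1 | intermediate
13 | {(4R,5S)-2,2,5-trimethyl-5-[[(2S)-5-oxooxolan-2-yl]methyl]-1,3-dioxolan-4-yl}methyl 4-methylbenzenesulfonate | O=C1CC[C@@H](C[C@]2(C)OC(C)(C)O[C@@H]2COS(=O)(=O)c2ccc(C)cc2)O1 | intermediate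
14 | umbelliferone (7-hydroxy-2H-chromen-2-one) | Oc1ccc2ccc(=O)oc2c1 | starting material
15 | 7-({(4R,5S)-2,2,5-trimethyl-5-[[(2S)-5-oxooxolan-2-yl]methyl]-1,3-dioxolan-4-yl}methoxy)-2H-chromen-2-one | O=C1CC[C@@H](C[C@]2(C)OC(C)(C)O[C@@H]2COc2ccc3ccc(=O)oc3c2)O1 | intermediate
16 | (5S)-3-[(dimethylamino)methyl]-5-({(4S,5R)-2,2,4-trimethyl-5-[[(2-oxo-2H-chromen-7-yl)oxy]methyl]-1,3-dioxolan-4-yl}methyl)oxolan-2-one, C3 epimers of the lactone | CN(C)CC1C[C@@H](C[C@]2(C)OC(C)(C)O[C@@H]2COc2ccc3ccc(=O)oc3c2)OC1=O | intermediate (not isolated)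
17 | N,N,N-trimethyl-1-[(5S)-2-oxo-5-({(4S,5R)-2,2,4-trimethyl-5-[[(2-oxo-2H-chromen-7-yl)oxy]methyl]-1,3-dioxolan-4-yl}methyl)oxolan-3-yl]methanaminium iodide | C[N+](C)(C)CC1C[C@@H](C[C@]2(C)OC(C)(C)O[C@@H]2COc2ccc3ccc(=O)oc3c2)OC1=O.[I-] | intermediate (not isolated)
18 | 7-({(4R,5S)-2,2,5-trimethyl-5-[[(2S)-4-methylidene-5-oxooxolan-2-yl]methyl]-1,3-dioxolan-4-yl}methoxy)-2H-chromen-2-one | C=C1C[C@@H](C[C@]2(C)OC(C)(C)O[C@@H]2COc2ccc3ccc(=O)oc3c2)OC1=O | intermediate
19 | (5S)-5-[(2S,3R)-2,3-dihydroxy-2-methyl-4-[(2-oxo-2H-chromen-7-yl)oxy]butyl]-3-methylideneoxolan-2-one | C=C1C[C@@H](C[C@](C)(O)[C@H](O)COc2ccc3ccc(=O)oc3c2)OC1=O | target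

**Step count**

Total: 13 steps. Longest linear sequence: 13 steps (1 to 19).

**Steps most likely to fail**

1. Step 7 (Proposed new method). Hydrogen abstraction at the inductively deactivated C5 methylene may be too slow against unproductive decay of H2O2. The catalyst may also discriminate poorly between the two C5 hydrogens beside the remote C3 centre and erode the C5 configuration.
 Fallback with known chemistry, from 7 back to 11: the C5 oxygen is introduced from the free C3 hydroxyl by hydroxyl-directed C–H silylation. Compound 7 is converted with Et2SiH2 and [Ir(cod)OMe]2 into the diethylsilyl ether F1. Heating F1 with [Ir(cod)OMe]2, 3,4,7,8-tetramethyl-1,10-phenanthroline and norbornene closes the oxasilolane F2 by silylation of the γ-methylene C5. Tamao–Fleming oxidation (H2O2, KHCO3, MeOH/THF) replaces silicon by hydroxyl with retention and cleaves the carbonate in the same operation, giving the tetrahydroxy tert-butyl ester F3. CF3CO2H then removes the tert-butyl group and closes the lactone to 11. C5 would here be set under substrate control through the five-membered oxasilolane; its sense has to be checked, and an unwanted C5 epimer would be removed at 11 or 12.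

2. Step 11. The SN2 displacement at the β-branched C1 by the weakly nucleophilic coumarin phenoxide may be sluggish, with loss of material to elimination or lactone opening at the temperature needed.
 Fallback, from 12 back to 15: acetonide formation and etherification are exchanged so that the C2 hydroxyl assists. Compound 12, 14 and Cs2CO3 in DMF at 50 °C first close the terminal epoxide F4 (O2 displaces the tosylate, no stereocentre is touched). The phenoxide opens F4 at the unhindered C1 to the diol ether F5. Me2C(OMe)2 with pyridinium 4-toluenesulfonate then gives 15.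

3. Step 12. The lactone enolate or the amide base may add to the coumarin, or quaternisation and elimination may stay incomplete.
 Fallback, from 15 back to 18: thermodynamic α-carboxylation with methoxymagnesium methyl carbonate (MeOMgOCO2Me, DMF, 120 °C) gives, after careful acidification, the lactone carboxylic acid F6. With aqueous formaldehyde and Et2NH in NaOAc/AcOH, F6 undergoes a Mannich reaction with decarboxylative elimination to 18. No amide base and no free lithium enolate are involved.

**Further compounds**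

F1 | step 7 | tert-butyl (6S)-6-[(diethylsilyl)oxy]-6-[(4R)-2-oxo-1,3-dioxolan-4-yl]heptanoate | CC(C)(C)OC(=O)CCCC[C@](C)(O[SiH](CC)CC)[C@@H]1OC(=O)OC1
F2 | step 7 | tert-butyl 3-{(3S,5S)-2,2-diethyl-5-methyl-5-[(4R)-2-oxo-1,3-dioxolan-4-yl]-1,2-oxasilolan-3-yl}propanoate | CC(C)(C)OC(=O)CC[C@H]1C[C@](C)(O[Si]1(CC)CC)[C@@H]2OC(=O)OC2
F3 | step 7 | tert-butyl (4S,6S,7R)-4,6,7,8-tetrahydroxy-6-methyloctanoate | CC(C)(C)OC(=O)CC[C@H](O)C[C@](C)(O)[C@H](O)CO
F4 | step 11 | (5S)-5-{(2S)-2-hydroxy-2-[(2R)-oxiran-2-yl]propyl}oxolan-2-one | O=C1CC[C@@H](C[C@](C)(O)[C@H]2CO2)O1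
F5 | step 11 | (5S)-5-[(2S,3R)-2,3-dihydroxy-2-methyl-4-[(2-oxo-2H-chromen-7-yl)oxy]butyl]oxolan-2-one | O=C1CC[C@@H](C[C@](C)(O)[C@H](O)COc2ccc3ccc(=O)oc3c2)O1
F6 | step 12 | (5S)-2-oxo-5-({(4S,5R)-2,2,4-trimethyl-5-[[(2-oxo-2H-chromen-7-yl)oxy]methyl]-1,3-dioxolan-4-yl}methyl)oxolane-3-carboxylic acid | OC(=O)C1C[C@@H](C[C@]2(C)OC(C)(C)O[C@@H]2COc2ccc3ccc(=O)oc3c2)OC1=O
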